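(The readings were generated by integration for substances that don't exist; the scatter is artificial.)

In a one-step world substrate goes straight to target and the capture agent plays no part, so the blue run's 4.3% at 15.0 min could stand unchanged for the flask asked about, which is the violet run followed on.

| setting | violet | blue | flask |
|---|---|---|---|
| substrate | 10 mM | 10 mM | 10 mM |
| gas | 0.69 mM (held) | 0.69 mM (held) | 0.69 mM (held) |
| capture agent | 3 mM | 4.5 mM | 3.00 mM |
| remark | the very flask that is asked about, followed so far | run made earlier |  |
| time |  |  | 15 min |

| run | time / min | target / % |
|---|---|---|
| violet | 0.667 | 0 |
| violet | 1.33 | 0 |
| violet | 2.00 | 0 |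
| violet | 2.50 | 0 |
| violet | 3.00 | 1.0 |
| blue | 1.33 | 0.4 |
| blue | 2.50 | 0 |
| blue | 4.00 | 0.8 |
| blue | 8.00 | 1.8 |
| blue | 15.0 | 4.3 |

(standard deviation of a reading: 0.5 percentage points)

- at the start none of the gas is in solution

* amount of target at 15 min, in percent of the substrate charged
* the change that raises the amount of target at 15 min, in percent of the substrate charged most ("none" if none brings more than 2 percentage points) (beta / theta / none)
* amount of target at 15 min, in percent of the substrate charged, after beta

- beta: doubling the transfer coefficient of the gas, all else as stated
- theta: doubling the saturation concentration of gas, all else as stated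

The lag in both runs points to steps before the target, so I treat the capture agent as a correction on blue's reading and compute only that. Blue's reading times blue's charge over the violet charge gives 6.45%, the inverse-charge figure: what target reaches if it goes as one over the capture charge. As a guess, I commit to halfway between the reading and that figure, 5.38%, with the 0.5 percentage points scatter of the one reading on it.

The forecast says 7%, higher than my figure, on the grounds that “less capture agent should mean less diversion”; it picks theta and gives 9% after beta.

The violet flask gives 5.49%, below the inverse-charge figure. The best change is theta, worth 2.6 points against 1.1 points for beta, which ends at 6.57%. The forecast held.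

    capture agent + intermediate B → trapped intermediate (k = 1.10 M⁻¹ s⁻¹)
    gas ⇌ reagent, rate k2*(csat - [reagent]) (kL = 0.0310 s⁻¹)
    substrate + reagent → intermediate A (k = 4.60 M⁻¹ s⁻¹)
    intermediate C → target (k = 0.00180 s⁻¹)
    substrate + target → side product B (k = 0.0630 M⁻¹ s⁻¹)
    intermediate C → side product A (k = 0.0150 s⁻¹)
    intermediate B → intermediate C (k = 0.0150 s⁻¹)
    intermediate A → intermediate B (k = 0.00970 s⁻¹)

At 5.89 min in the violet flask, intermediate B turns into intermediate C 5.2 times as fast as the capture agent traps it. That selectivity factor puts the trap at 16.1% of intermediate B's use at that moment, a side exit and so a correction.

For the neighbour flask with 1.2 mM of capture agent, the inverse-charge figure scaled on gives 16.1%. The computed result is 6.02%, below that figure and 0.53 points above the violet flask, so in this neighbour flask the figure overshoots.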